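**Retrosynthetic overview**

1. Numbering (germacrane): C1 furanone C=O, C2=C3 furanone alkene (C3 on the ring O), C4(Me)=C5 Z-alkene, C6 lactone carbinol, C7, C8 (butenoate), C9 (acetate), C10 quaternary ether carbon, C11/C12/C13 lactone α-carbon, carbonyl and methylene. The route rests on the C6–C7–C8 triad: C11 on C7 and the acyloxy oxygen on C8 are neighbours and anti, next to the lactone oxygen on C6, so both can come from one cyclopropane C7–C8–C11 tied to O6 through C12.
2. Last ring: the ten-membered carbocycle, by C9–C10 aldol of a C10–H furanone onto a C9 aldehyde, then acetylation of O9.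
3. Furanone ring (O–C10–C1–C2=C3) from a C2≡C3 ynone carrying a lactoyl unit (alkyne acylation, gold cyclisation).
4. C8–O ester by SN2 opening of the cyclopropane bond C8–C11 with the side-chain carboxylate; C13 by decarboxylative methylenation of the remaining tert-butyl ester.
5. γ-Lactone and cyclopropane together from an O6 diazomalonate (rhodium carbenoid onto E-C7=C8); C6 from an asymmetric alkenylzinc addition to a Z-enynal. Ring order: lactone and cyclopropane (step 7), furanone (step 18), carbocycle (step 20).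

Key step: step 7

Remark: salts that are only the deprotonated form of a numbered compound and return to it on work-up are not numbered separately; the C9 silyl ether is TBDPS so that it survives the acidolysis in step 12.

**Route**

Step 1
Reactants: 1 (Z)-3-methylpent-2-en-4-yn-1-ol
Product: 3 (Z)-3-methyl-5-(trimethylsilyl)pent-2-en-4-yn-1-ol, via bis-silylated enynol 2 (not isolated)
Conditions: n-BuLi (2.2 equiv), THF, −78 → 0 °C; TMSCl (2.3 equiv); then 1 M HCl, THF, 0 °C
Reagents that add atoms: chlorotrimethylsilane, C[Si](C)(C)Cl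
Why: Alkoxide and acetylide are both silylated and the labile O–Si bond alone is hydrolysed on acidic work-up (acetylide C-silylation), leaving the Z-alkene untouched.

Step 2
Reactants: 3 (Z)-3-methyl-5-(trimethylsilyl)pent-2-en-4-yn-1-ol
Product: 4 (Z)-3-methyl-5-(trimethylsilyl)pent-2-en-4-ynal
Conditions: MnO2 (activated, excess), CH2Cl2, rt, dark
Reagents that add atoms: none
Why: Allylic alcohol oxidation with MnO2 is neutral and should keep the Z geometry of the enal, which is used at once.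

Step 3
Reactants: 5 propargyl alcohol
Product: 6 tert-butyl(diphenyl)(prop-2-yn-1-yloxy)silane
Conditions: TBDPSCl, imidazole, DMF, 0 °C → rt
Reagents that add atoms: tert-butylchlorodiphenylsilane, CC(C)(C)[Si](Cl)(c1ccccc1)c1ccccc1
Why: Standard silyl ether formation on a primary alcohol.

Step 4
Reactants: 6 tert-butyl(diphenyl)(prop-2-yn-1-yloxy)silane; 4 (Z)-3-methyl-5-(trimethylsilyl)pent-2-en-4-ynal
Product: 9 (2E,4S,5Z)-1-(tert-butyldiphenylsilyloxy)-6-methyl-8-(trimethylsilyl)octa-2,5-dien-7-yn-4-ol, via alkenylborane 7 (not isolated), via alkenylmethylzinc 8 (not isolated)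
Conditions: 6 (1.25 equiv), Cy2BH (preformed solid, 1.2 equiv), toluene, 0 °C → rt; Me2Zn (1.3 equiv), −78 °C; (2S)-(−)-3-exo-morpholinoisoborneol [(−)-MIB, 5 mol%]; 4, −30 → −10 °C; aq. NH4Cl
Reagents that add atoms: none
Why: Syn hydroboration gives the E-alkenylborane, boron-to-zinc exchange gives the alkenylzinc, and the amino-alcohol-catalysed addition (Oppolzer–Walsh alkenylzinc addition) with (−)-MIB delivers the alkenyl group to the Si face of the aldehyde, which sets C6 as the (S)-carbinol.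

Step 5
Reactants: 9 (2E,4S,5Z)-1-(tert-butyldiphenylsilyloxy)-6-methyl-8-(trimethylsilyl)octa-2,5-dien-7-yn-4-ol; 10 mono-tert-butyl malonate
Product: 11 tert-butyl (2E,4S,5Z)-1-(tert-butyldiphenylsilyloxy)-6-methyl-8-(trimethylsilyl)octa-2,5-dien-7-yn-4-yl malonate
Conditions: DCC, DMAP (0.1 equiv), CH2Cl2, 0 °C → rt
Reagents that add atoms: none
Why: Steglich esterification acylates the secondary bis-allylic alcohol under neutral conditions without touching C6.

Step 6
Reactants: 11 mixed malonate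
Product: 12 tert-butyl (2E,4S,5Z)-1-(tert-butyldiphenylsilyloxy)-6-methyl-8-(trimethylsilyl)octa-2,5-dien-7-yn-4-yl 2-diazomalonate
Conditions: 4-acetamidobenzenesulfonyl azide (p-ABSA), Et3N, MeCN, 0 °C → rt
Reagents that add atoms: 4-acetamidobenzenesulfonyl azide, CC(=O)Nc1ccc(cc1)S(=O)(=O)N=[N+]=[N-]
Why: Regitz diazo transfer to the acidic malonate CH2 is reliable and the diazomalonate is stable enough to purify.

Step 7
Reactants: 12 bis-allylic tert-butyl diazomalonate
Product: 13 tert-butyl (1S,4R,5S,6S)-6-[(tert-butyldiphenylsilyloxy)methyl]-4-[(Z)-2-methyl-4-(trimethylsilyl)but-1-en-3-yn-1-yl]-2-oxo-3-oxabicyclo[3.1.0]hexane-1-carboxylate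
Conditions: Rh2(OAc)4 (2 mol%), ClCH2CH2Cl, 70 °C, syringe-pump addition of 12 (final 0.01 M)
Reagents that add atoms: none
Why: Rh2(OAc)4 expels N2 from the diazomalonate to give an electrophilic rhodium carbenoid at C11, which adds in one concerted, asynchronous syn [2+1] event to the E C7=C8 alkene and forms C11–C7 and C11–C8. The closest known reaction type is the rhodium- or copper-catalysed intramolecular cyclopropanation of allylic diazoacetates and diazomalonates to 3-oxabicyclo[3.1.0]hexan-2-ones. The γ-lactone (O6–C12–C11–C7–C6) closes in the 5-exo sense as the tethered carbenoid reaches the proximal alkene carbon C7, and the cyclopropane (C7–C8–C11) closes in the same event, so the two rings are necessarily cis-fused. C8 relative to C7 follows from the stereospecific syn addition to the E-alkene (C9 ends trans to C6 on the three-membered ring), C11 follows from the cis fusion, and C7 relative to C6 follows from the enyne arm on C6 taking the convex (exo) side of the forming bicycle, away from the cyclopropane. The step needs site selectivity for C7=C8, which the substrate secures because C4=C5 is trisubstituted, Z and deactivated by the alkynyl group while the alkyne is capped by SiMe3, and it needs exo facial selectivity, which rests only on the steric bias of the C6 arm in the folded transition state.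

Step 8
Reactants: 14 tert-butyl acrylate; 15 acetaldehyde
Product: 16 tert-butyl 3-hydroxy-2-methylidenebutanoate (racemic)
Conditions: DABCO (1 equiv), 1,4-dioxane/H2O (1:1), rt
Reagents that add atoms: none
Why: Morita–Baylis–Hillman reaction of an acrylate with a reactive aliphatic aldehyde; the stereocentre is removed in step 9.

Step 9
Reactants: 16 tert-butyl 3-hydroxy-2-methylidenebutanoate
Product: 18 tert-butyl (E)-2-(acetoxymethyl)but-2-enoate, via secondary allylic acetate 17 (not isolated)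
Conditions: Ac2O, Et3N, DMAP (cat.), THF, 0 °C → rt; then DABCO (0.2 equiv), 65 °C
Reagents that add atoms: acetic anhydride, CC(=O)OC(C)=O
Why: Acetylation followed by amine-catalysed SN2′–SN2′ 1,3-transposition of the Baylis–Hillman acetate should give the more stable trisubstituted alkene with the ester trans to the methyl group (E).

Step 10
Reactants: 18 tert-butyl (E)-2-(acetoxymethyl)but-2-enoate
Product: 19 (E)-2-(acetoxymethyl)but-2-enoic acid
Conditions: TFA, CH2Cl2, 0 °C → rt
Reagents that add atoms: none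
Why: Acidolysis of the tert-butyl ester (loss of isobutene) leaves the allylic acetate and the alkene geometry intact.

Step 11
Reactants: 13 cyclopropane-fused lactone; 19 (E)-2-(acetoxymethyl)but-2-enoic acid
Product: 20 tert-butyl (4S,5R)-4-[(1S)-1-{[(E)-2-(acetoxymethyl)but-2-enoyl]oxy}-2-(tert-butyldiphenylsilyloxy)ethyl]-5-[(Z)-2-methyl-4-(trimethylsilyl)but-1-en-3-yn-1-yl]-2-oxooxolane-3-carboxylate (C11 epimers)
Conditions: 19 (3 equiv), Cs2CO3 (0.3 equiv), dry DMF, 60 °C
Reagents that add atoms: none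
Why: Homoconjugate SN2 opening of a cyclopropane activated by two acyl groups on C11: the caesium carboxylate attacks the less substituted exocyclic carbon C8 opposite to the departing C11, so C8 is inverted and O8 ends anti to C11 (8S), and the lactone–ester enolate is protonated by the excess acid.

Step 12
Reactants: 20 ring-opened lactone tert-butyl ester
Product: 22 (1S)-2-(tert-butyldiphenylsilyloxy)-1-{(2R,3S)-4-methylidene-2-[(Z)-2-methyl-4-(trimethylsilyl)but-1-en-3-yn-1-yl]-5-oxooxolan-3-yl}ethyl (E)-2-(acetoxymethyl)but-2-enoate, via lactone carboxylic acid 21 (not isolated)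
Conditions: TFA, CH2Cl2, 0 °C → rt; evaporate; then H2C=NMe2+ I− (Eschenmoser's salt, 1.5 equiv), MeCN, 45 °C
Reagents that add atoms: N,N-dimethylmethyleneiminium iodide, C[N+](C)=C.[I-]
Why: Acidolysis gives the malonic half-acid, whose Mannich adduct loses CO2 and dimethylamine (decarboxylative methylenation) to give the C11=C13 methylene; the amine leaves as its hydroiodide, so no free amine meets the side chain.

Step 13
Reactants: 22 silylated enyne methylene lactone
Product: 23 (1S)-2-(tert-butyldiphenylsilyloxy)-1-{(2R,3S)-4-methylidene-2-[(Z)-2-methylbut-1-en-3-yn-1-yl]-5-oxooxolan-3-yl}ethyl (E)-2-(acetoxymethyl)but-2-enoate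
Conditions: AgNO3 (0.1 equiv), acetone/H2O (4:1), rt, dark
Reagents that add atoms: none
Why: Silver-catalysed protodesilylation removes only the alkynyl SiMe3 group and should spare the acetates, the methylene lactone and the TBDPS ether.

Step 14
Reactants: 24 ethyl (S)-lactate
Product: 25 ethyl (S)-2-(tert-butyldimethylsilyloxy)propanoate
Conditions: TBSCl, imidazole, DMF, 0 °C → rt
Reagents that add atoms: tert-butylchlorodimethylsilane, CC(C)(C)[Si](C)(C)Cl
Why: Standard silylation of the secondary alcohol.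

Step 15
Reactants: 25 ethyl (S)-2-(tert-butyldimethylsilyloxy)propanoate
Product: 26 (S)-2-(tert-butyldimethylsilyloxy)propanoic acid
Conditions: LiOH, THF/H2O, 0 °C; 1 M HCl to pH 4 at 0 °C
Reagents that add atoms: lithium hydroxide, [Li+].[OH-]
Why: Ester saponification; the hindered silyl ether should survive brief cold acidification.

Step 16
Reactants: 23 terminal enyne; 26 (S)-2-(tert-butyldimethylsilyloxy)propanoic acid
Product: 28 (1S)-2-(tert-butyldiphenylsilyloxy)-1-{(2R,3S)-2-[(1Z,6S)-6-(tert-butyldimethylsilyloxy)-2-methyl-5-oxohept-1-en-3-yn-1-yl]-4-methylidene-5-oxooxolan-3-yl}ethyl (E)-2-(acetoxymethyl)but-2-enoate, via silyloxypropanoyl chloride 27 (not isolated)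
Conditions: 26, 1-chloro-N,N,2-trimethylprop-1-en-1-amine, CH2Cl2, 0 °C → rt; then 23, CuI (10 mol%), Et3N (2 equiv), THF, rt
Reagents that add atoms: none
Why: The acid chloride is made under neutral conditions and acylates the copper acetylide formed with CuI and Et3N (copper-catalysed alkyne acylation), which avoids strong base and palladium in the presence of the methylene lactone and the allylic acetate.

Step 17
Reactants: 28 bis-silylated ynone
Product: 29 (1S)-2-hydroxy-1-{(2R,3S)-2-[(1Z,6S)-6-hydroxy-2-methyl-5-oxohept-1-en-3-yn-1-yl]-4-methylidene-5-oxooxolan-3-yl}ethyl (E)-2-(acetoxymethyl)but-2-enoate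
Conditions: HF·pyridine, THF, 0 °C → rt
Reagents that add atoms: none
Why: Fluoride-driven cleavage of both silyl ethers under mildly acidic conditions, which disfavour acyl migration from O8 to O9.

Step 18
Reactants: 29 dihydroxy ynone
Product: 30 (1S)-2-hydroxy-1-{(2R,3S)-4-methylidene-2-[(Z)-2-((5S)-5-methyl-4-oxo-4,5-dihydrofuran-2-yl)prop-1-en-1-yl]-5-oxooxolan-3-yl}ethyl (E)-2-(acetoxymethyl)but-2-enoate
Conditions: (4-CF3C6H4)3PAuCl (5 mol%), AgOTf (5 mol%), toluene, rt
Reagents that add atoms: none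
Why: Cationic monovalent gold activates the ynone for 5-endo-dig attack of the C10 hydroxyl on C3 (hydroxy ynone to 3(2H)-furanone cyclisation); C10 keeps the lactate configuration but is enolisable and is reset in step 20.

Step 19
Reactants: 30 furanone primary alcohol
Product: 31 (1S)-1-{(2R,3S)-4-methylidene-2-[(Z)-2-((5S)-5-methyl-4-oxo-4,5-dihydrofuran-2-yl)prop-1-en-1-yl]-5-oxooxolan-3-yl}-2-oxoethyl (E)-2-(acetoxymethyl)but-2-enoate
Conditions: Dess–Martin periodinane, CH2Cl2, 0 °C → rt; used at once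
Reagents that add atoms: none
Why: Dess–Martin oxidation of the only free alcohol gives the C9 aldehyde under non-basic conditions, which protects the α-acyloxy centre C8 from epimerisation.

Step 20
Reactants: 31 furanone aldehyde
Product: 32 (6R,7S,8S,9S,10R)-8-[(E)-2-(acetoxymethyl)but-2-enoyloxy]-9-hydroxy-1-oxo-3,10-epoxygermacra-2,4(Z),11(13)-trien-12,6-olide
Conditions: MgBr2·OEt2 (3 equiv), i-Pr2NEt (3 equiv), CH2Cl2 (0.002 M), −20 → 0 °C; pH 7 buffer
Reagents that add atoms: none
Why: Intramolecular aldol addition through a magnesium furanolate made by soft enolisation of the acidic C10–H: C10 (R) should follow because the trans-fused lactone holds O6 and C11 equatorial on the forming ring, so the C7–C8–C9 arm can reach only one face of the flat furanolate, and C9 (S) should follow from a magnesium-bridged closed transition state that keeps the aldehyde oxygen beside the enolate oxygen with C9–H turned outward.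

Step 21
Reactants: 32 C9 alcohol
Product: 33 CNP0325609.1, (6R,7S,8S,9S,10R)-9-acetoxy-8-[(E)-2-(acetoxymethyl)but-2-enoyloxy]-1-oxo-3,10-epoxygermacra-2,4(Z),11(13)-trien-12,6-olide
Conditions: Ac2O, pyridine, DMAP (cat.), CH2Cl2, 0 °C
Reagents that add atoms: acetic anhydride, CC(=O)OC(C)=O
Why: Nucleophile-catalysed acetylation of the hindered secondary alcohol at low temperature, with the acylation intended to outrun retro-aldol cleavage.

**Compound list**

1 | (Z)-3-methylpent-2-en-4-yn-1-ol | C#C/C(C)=C\CO | starting material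
2 | (Z)-trimethyl{[3-methyl-5-(trimethylsilyl)pent-2-en-4-yn-1-yl]oxy}silane | C[Si](C)(C)C#C/C(C)=C\CO[Si](C)(C)C | intermediate
3 | (Z)-3-methyl-5-(trimethylsilyl)pent-2-en-4-yn-1-ol | C[Si](C)(C)C#C/C(C)=C\CO | intermediate
4 | (Z)-3-methyl-5-(trimethylsilyl)pent-2-en-4-ynal | C[Si](C)(C)C#C/C(C)=C\C=O | intermediate
5 | propargyl alcohol | C#CCO | starting material
6 | tert-butyl(diphenyl)(prop-2-yn-1-yloxy)silane | C#CCO[Si](c1ccccc1)(c1ccccc1)C(C)(C)C | intermediate
7 | (E)-[3-(tert-butyldiphenylsilyloxy)prop-1-en-1-yl]dicyclohexylborane | CC(C)(C)[Si](OC/C=C/B(C1CCCCC1)C1CCCCC1)(c1ccccc1)c1ccccc1 | intermediate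
8 | (E)-[3-(tert-butyldiphenylsilyloxy)prop-1-en-1-yl](methyl)zinc | C[Zn]/C=C/CO[Si](c1ccccc1)(c1ccccc1)C(C)(C)C | intermediate
9 | (2E,4S,5Z)-1-(tert-butyldiphenylsilyloxy)-6-methyl-8-(trimethylsilyl)octa-2,5-dien-7-yn-4-ol | C[Si](C)(C)C#C/C(C)=C\[C@@H](O)/C=C/CO[Si](c1ccccc1)(c1ccccc1)C(C)(C)C | intermediate
10 | mono-tert-butyl malonate | CC(C)(C)OC(=O)CC(=O)O | starting material
11 | tert-butyl (2E,4S,5Z)-1-(tert-butyldiphenylsilyloxy)-6-methyl-8-(trimethylsilyl)octa-2,5-dien-7-yn-4-yl malonate | C[Si](C)(C)C#C/C(C)=C\[C@@H](OC(=O)CC(=O)OC(C)(C)C)/C=C/CO[Si](c1ccccc1)(c1ccccc1)C(C)(C)C | intermediate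
12 | tert-butyl (2E,4S,5Z)-1-(tert-butyldiphenylsilyloxy)-6-methyl-8-(trimethylsilyl)octa-2,5-dien-7-yn-4-yl 2-diazomalonate | C[Si](C)(C)C#C/C(C)=C\[C@@H](OC(=O)C(=[N+]=[N-])C(=O)OC(C)(C)C)/C=C/CO[Si](c1ccccc1)(c1ccccc1)C(C)(C)C | intermediate
13 | tert-butyl (1S,4R,5S,6S)-6-[(tert-butyldiphenylsilyloxy)methyl]-4-[(Z)-2-methyl-4-(trimethylsilyl)but-1-en-3-yn-1-yl]-2-oxo-3-oxabicyclo[3.1.0]hexane-1-carboxylate | CC(C)(C)OC(=O)[C@]12C(=O)O[C@H](/C=C(/C)C#C[Si](C)(C)C)[C@H]1[C@@H]2CO[Si](c3ccccc3)(c3ccccc3)C(C)(C)C | intermediate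
14 | tert-butyl acrylate | C=CC(=O)OC(C)(C)C | starting material
15 | acetaldehyde | CC=O | starting material
16 | tert-butyl 3-hydroxy-2-methylidenebutanoate (racemic) | CC(O)C(=C)C(=O)OC(C)(C)C | intermediate
17 | tert-butyl 3-acetoxy-2-methylidenebutanoate (racemic) | CC(OC(C)=O)C(=C)C(=O)OC(C)(C)C | intermediate
18 | tert-butyl (E)-2-(acetoxymethyl)but-2-enoate | C/C=C(\COC(C)=O)C(=O)OC(C)(C)C | intermediate
19 | (E)-2-(acetoxymethyl)but-2-enoic acid | C/C=C(\COC(C)=O)C(=O)O | intermediate
20 | tert-butyl (4S,5R)-4-[(1S)-1-{[(E)-2-(acetoxymethyl)but-2-enoyl]oxy}-2-(tert-butyldiphenylsilyloxy)ethyl]-5-[(Z)-2-methyl-4-(trimethylsilyl)but-1-en-3-yn-1-yl]-2-oxooxolane-3-carboxylate (C3 epimers) | CC(C)(C)OC(=O)C1C(=O)O[C@H](/C=C(/C)C#C[Si](C)(C)C)[C@H]1[C@@H](CO[Si](c2ccccc2)(c2ccccc2)C(C)(C)C)OC(=O)/C(=C/C)COC(C)=O | intermediate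
21 | (4S,5R)-4-[(1S)-1-{[(E)-2-(acetoxymethyl)but-2-enoyl]oxy}-2-(tert-butyldiphenylsilyloxy)ethyl]-5-[(Z)-2-methyl-4-(trimethylsilyl)but-1-en-3-yn-1-yl]-2-oxooxolane-3-carboxylic acid (C3 epimers) | OC(=O)C1C(=O)O[C@H](/C=C(/C)C#C[Si](C)(C)C)[C@H]1[C@@H](CO[Si](c2ccccc2)(c2ccccc2)C(C)(C)C)OC(=O)/C(=C/C)COC(C)=O | intermediate
22 | (1S)-2-(tert-butyldiphenylsilyloxy)-1-{(2R,3S)-4-methylidene-2-[(Z)-2-methyl-4-(trimethylsilyl)but-1-en-3-yn-1-yl]-5-oxooxolan-3-yl}ethyl (E)-2-(acetoxymethyl)but-2-enoate | C=C1C(=O)O[C@H](/C=C(/C)C#C[Si](C)(C)C)[C@H]1[C@@H](CO[Si](c2ccccc2)(c2ccccc2)C(C)(C)C)OC(=O)/C(=C/C)COC(C)=O | intermediate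
23 | (1S)-2-(tert-butyldiphenylsilyloxy)-1-{(2R,3S)-4-methylidene-2-[(Z)-2-methylbut-1-en-3-yn-1-yl]-5-oxooxolan-3-yl}ethyl (E)-2-(acetoxymethyl)but-2-enoate | C=C1C(=O)O[C@H](/C=C(/C)C#C)[C@H]1[C@@H](CO[Si](c2ccccc2)(c2ccccc2)C(C)(C)C)OC(=O)/C(=C/C)COC(C)=O | intermediate
24 | ethyl (S)-lactate | C[C@H](O)C(=O)OCC | starting material
25 | ethyl (S)-2-(tert-butyldimethylsilyloxy)propanoate | C[C@H](O[Si](C)(C)C(C)(C)C)C(=O)OCC | intermediate
26 | (S)-2-(tert-butyldimethylsilyloxy)propanoic acid | C[C@H](O[Si](C)(C)C(C)(C)C)C(=O)O | intermediate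
27 | (S)-2-(tert-butyldimethylsilyloxy)propanoyl chloride | C[C@H](O[Si](C)(C)C(C)(C)C)C(Cl)=O | intermediate
28 | (1S)-2-(tert-butyldiphenylsilyloxy)-1-{(2R,3S)-2-[(1Z,6S)-6-(tert-butyldimethylsilyloxy)-2-methyl-5-oxohept-1-en-3-yn-1-yl]-4-methylidene-5-oxooxolan-3-yl}ethyl (E)-2-(acetoxymethyl)but-2-enoate | C=C1C(=O)O[C@H](/C=C(/C)C#CC(=O)[C@H](C)O[Si](C)(C)C(C)(C)C)[C@H]1[C@@H](CO[Si](c2ccccc2)(c2ccccc2)C(C)(C)C)OC(=O)/C(=C/C)COC(C)=O | intermediate
29 | (1S)-2-hydroxy-1-{(2R,3S)-2-[(1Z,6S)-6-hydroxy-2-methyl-5-oxohept-1-en-3-yn-1-yl]-4-methylidene-5-oxooxolan-3-yl}ethyl (E)-2-(acetoxymethyl)but-2-enoate | C=C1C(=O)O[C@H](/C=C(/C)C#CC(=O)[C@H](C)O)[C@H]1[C@@H](CO)OC(=O)/C(=C/C)COC(C)=O | intermediate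
30 | (1S)-2-hydroxy-1-{(2R,3S)-4-methylidene-2-[(Z)-2-((5S)-5-methyl-4-oxo-4,5-dihydrofuran-2-yl)prop-1-en-1-yl]-5-oxooxolan-3-yl}ethyl (E)-2-(acetoxymethyl)but-2-enoate | C=C1C(=O)O[C@H](/C=C(/C)C2=CC(=O)[C@H](C)O2)[C@H]1[C@@H](CO)OC(=O)/C(=C/C)COC(C)=O | intermediate
31 | (1S)-1-{(2R,3S)-4-methylidene-2-[(Z)-2-((5S)-5-methyl-4-oxo-4,5-dihydrofuran-2-yl)prop-1-en-1-yl]-5-oxooxolan-3-yl}-2-oxoethyl (E)-2-(acetoxymethyl)but-2-enoate | C=C1C(=O)O[C@H](/C=C(/C)C2=CC(=O)[C@H](C)O2)[C@H]1[C@@H](C=O)OC(=O)/C(=C/C)COC(C)=O | intermediate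
32 | (6R,7S,8S,9S,10R)-8-[(E)-2-(acetoxymethyl)but-2-enoyloxy]-9-hydroxy-1-oxo-3,10-epoxygermacra-2,4(Z),11(13)-trien-12,6-olide | C=C1C(=O)O[C@@H]2/C=C(/C)C3=CC(=O)[C@](C)(O3)[C@@H](O)[C@@H](OC(=O)/C(=C/C)COC(C)=O)[C@@H]12 | intermediate
33 | CNP0325609.1, (6R,7S,8S,9S,10R)-9-acetoxy-8-[(E)-2-(acetoxymethyl)but-2-enoyloxy]-1-oxo-3,10-epoxygermacra-2,4(Z),11(13)-trien-12,6-olide | C=C1C(=O)O[C@@H]2/C=C(/C)C3=CC(=O)[C@](C)(O3)[C@@H](OC(C)=O)[C@@H](OC(=O)/C(=C/C)COC(C)=O)[C@@H]12 | target

**Step count**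

Total: 21 steps. Longest linear sequence: 15 steps (1, 2, 4, 5, 6, 7, 11, 12, 13, 16, 17, 18, 19, 20, 21, from compound 1).

**Steps most likely to fail**

Step 20 (aldol ring closure). The strained ring may not close, or may reopen by retro-aldol because the furanolate is a good leaving group. The aldehyde may be attacked on the wrong face and give the C9 epimer. C8 may epimerise through the aldehyde enol, and intermolecular aldol may compete. Fallback, from 31 back to 32: 31 would be silylated to its 3-silyloxyfuran (TMSOTf, Et3N, CH2Cl2, −78 °C) and brominated with NBS at C10 to give the C10-bromo furanone aldehyde F1. SmI2 (2.2 equiv, THF, −78 °C, high dilution) would then reduce the C–Br bond to a trivalent samarium furanolate, which closes the ring by an intramolecular Reformatsky reaction through a chelated transition state and gives 32 as its samarium aldolate. This is non-basic and held against reversal until the cold quench.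

Step 11 (cyclopropane opening). The carboxylate may attack the hindered secondary C8 too slowly, so that acyl attack on the lactone, substitution at the allylic acetate of the side chain or loss of silyl groups take over on heating. Fallback, from 9 back to 20: 9 would undergo matched, erythro-selective Sharpless epoxidation of C7=C8 (Ti(Oi-Pr)4, D-(−)-diisopropyl tartrate, t-BuOOH, 4 Å sieves, CH2Cl2, −20 °C; the Z enyne alkene reacts far more slowly) to give the epoxy alcohol F2. Esterification with 10 (DCC, DMAP) would give the epoxy malonate F3. DBU and LiCl in MeCN would then send the malonate carbon C11 into C7 in a 5-exo epoxide opening with inversion, placing C11 and O8 anti as required and giving the hydroxy lactone F4. Immediate Yamaguchi esterification of the C8 hydroxyl with 19 (2,4,6-trichlorobenzoyl chloride, Et3N, DMAP, toluene) would give 20. The free C8 alcohol exists for one step only, to limit translactonisation.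

Step 7 (key cyclopropanation). The carbenoid may dimerise or add to the enyne π-system, and the C6 arm may control the face poorly, giving the C6-endo diastereomer. Fallback, from 11 back to 13: 11 would undergo stereospecific ionic iodocarbocyclisation (I2, Ti(Ot-Bu)4, CuO, CH2Cl2), in which the iodonium ion of the more electron-rich C7=C8 alkene is opened anti by the malonate carbon in a 5-exo closure to the thermodynamically preferred 4,5-trans lactone, the iodo lactone F5. DBU in THF would then close C11 onto C8 with inversion (3-exo-tet) to give 13, with the same net syn addition to the E-alkene as the carbenoid route.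

Further compounds
F1 | step 20 | (1S)-1-{(2R,3S)-2-[(Z)-2-(5-bromo-5-methyl-4-oxo-4,5-dihydrofuran-2-yl)prop-1-en-1-yl]-4-methylidene-5-oxooxolan-3-yl}-2-oxoethyl (E)-2-(acetoxymethyl)but-2-enoate (C10 epimers) | C=C1C(=O)O[C@H](/C=C(/C)C2=CC(=O)C(C)(Br)O2)[C@H]1[C@@H](C=O)OC(=O)/C(=C/C)COC(C)=O
F2 | step 11 | (1R,2Z)-1-[(2R,3R)-3-{[(tert-butyldiphenylsilyl)oxy]methyl}oxiran-2-yl]-3-methyl-5-(trimethylsilyl)pent-2-en-4-yn-1-ol | C[Si](C)(C)C#C/C(C)=C\[C@@H](O)[C@H]1O[C@@H]1CO[Si](c2ccccc2)(c2ccccc2)C(C)(C)C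
F3 | step 11 | tert-butyl (1R,2Z)-1-[(2R,3R)-3-{[(tert-butyldiphenylsilyl)oxy]methyl}oxiran-2-yl]-3-methyl-5-(trimethylsilyl)pent-2-en-4-yn-1-yl malonate | C[Si](C)(C)C#C/C(C)=C\[C@@H](OC(=O)CC(=O)OC(C)(C)C)[C@H]1O[C@@H]1CO[Si](c2ccccc2)(c2ccccc2)C(C)(C)C
F4 | step 11 | tert-butyl (4R,5R)-4-[(1S)-2-(tert-butyldiphenylsilyloxy)-1-hydroxyethyl]-5-[(Z)-2-methyl-4-(trimethylsilyl)but-1-en-3-yn-1-yl]-2-oxooxolane-3-carboxylate (C3 epimers) | CC(C)(C)OC(=O)C1C(=O)O[C@H](/C=C(/C)C#C[Si](C)(C)C)[C@H]1[C@H](O)CO[Si](c2ccccc2)(c2ccccc2)C(C)(C)C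
F5 | step 7 | tert-butyl (4S,5R)-4-[(1S)-2-(tert-butyldiphenylsilyloxy)-1-iodoethyl]-5-[(Z)-2-methyl-4-(trimethylsilyl)but-1-en-3-yn-1-yl]-2-oxooxolane-3-carboxylate (C3 epimers) | CC(C)(C)OC(=O)C1C(=O)O[C@H](/C=C(/C)C#C[Si](C)(C)C)[C@H]1[C@H](I)CO[Si](c2ccccc2)(c2ccccc2)C(C)(C)C
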